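**Retrosynthetic overview**
- C16–C17 is cut last: B-alkyl Suzuki–Miyaura coupling of the 9-BBN adduct of the exocyclic alkene C18=C17 (right half) with an (E)-enol triflate at C16 (left half).
- Right half: the oxepane (O28, C29, C19, C21, C22, C23, C25) has its carbinol C23 next to the gem-dimethyl ether carbon C25. Taking out C22 leaves a trans-fused 2,2-dimethyltetrahydropyran-3-one, so C22 is put in by diazo insertion between C21 and C23.
- Ring order, right half: cyclohexane (from the dione), then pyran (hydroxy epoxide closure at C25), then oxepane (ring enlargement); C32 and C18 are set afterwards from the exocyclic alkene.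
- Ring order, left half: cyclopentenone, then seven-membered ring by metathesis, then hydroxyl-directed hydrogenation for the cis fusion; C2 methyl and C16 triflate come from one conjugate addition.

Key step: step 8

Remark: atom numbers (C1 to O34) follow the non-hydrogen atoms of the target SMILES and are used for all intermediates. Compounds 1, 2, 11, 20, 21 and 24 are taken as commercial. In step 17 the ligand antipode that gives the 9R carbinol is assumed to be chosen.

**Right half**

Step 1
Reactants: 1 2-methylcyclohexane-1,3-dione; 2 prenyl bromide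
Product: 3 2-methyl-2-(3-methylbut-2-en-1-yl)cyclohexane-1,3-dione
Conditions: NaOH (1 M aq), rt
Reagents that add atoms: prenyl bromide (2), CC(C)=CCBr
Why: C-alkylation of the 1,3-dione enolate by an allylic bromide in water, where C-attack beats O-attack, builds quaternary C19 with methyl C20 and the C21–C23=C25 chain; the product is still achiral.

Step 2
Reactants: 3 2-methyl-2-(3-methylbut-2-en-1-yl)cyclohexane-1,3-dione
Product: 4 (2S,3S)-3-hydroxy-2-methyl-2-(3-methylbut-2-en-1-yl)cyclohexan-1-one
Conditions: baker's yeast (Saccharomyces cerevisiae), sucrose, H2O, 30 °C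
Reagents that add atoms: none
Why: Enantiotopic-group-selective yeast reduction of a 2,2-disubstituted cyclohexane-1,3-dione should reduce one carbonyl from the methyl face, which fixes C19 in the required 2S sense and puts the 3S hydroxyl cis to the prenyl group; that carbinol is only a marker and is erased in step 4.

Step 3
Reactants: 4 (2S,3S)-hydroxy ketone
Product: 5 (1S,2R)-2-methyl-3-methylidene-2-(3-methylbut-2-en-1-yl)cyclohexan-1-ol
Conditions: Zn, CH2Br2, TiCl4, THF/CH2Cl2, 0 °C to rt
Reagents that add atoms: dibromomethane, BrCBr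
Why: Takai–Lombardo methylenation turns the hindered C18 ketone into the exocyclic alkene C18=C17 under non-basic conditions, so the β-hydroxy ketone cannot undergo the retro-aldol cleavage that a phosphorus ylide would risk.

Step 4
Reactants: 5 cis hydroxy alkene
Product: 6 (R)-2-methyl-3-methylidene-2-(3-methylbut-2-en-1-yl)cyclohexan-1-one
Conditions: Dess–Martin periodinane, NaHCO3, CH2Cl2, rt
Reagents that add atoms: none
Why: Dess–Martin oxidation removes the wrongly placed (cis) carbinol and leaves a ketone whose only stereocentre, quaternary C19, cannot epimerise.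

Step 5
Reactants: 6 (R)-ketone
Product: 7 (1R,2R)-2-methyl-3-methylidene-2-(3-methylbut-2-en-1-yl)cyclohexan-1-ol
Conditions: (S)-2-methyl-CBS-oxazaborolidine (20 mol %), catecholborane, toluene, −78 °C
Reagents that add atoms: none
Why: Corey–Bakshi–Shibata reduction under reagent control: the catalyst should treat quaternary C19 as the large flank and C30H2 as the small one and give the 29R alcohol, trans to the C21 chain and cis to the methyl, since the intrinsic methyl/prenyl bias is small; catecholborane at −78 °C leaves both alkenes alone.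

Step 6
Reactants: 7 trans hydroxy alkene
Product: 9 (4aR,8aR)-2,2,4a-trimethyl-5-methylideneoctahydro-2H-chromen-3-ol as both C23 epimers, via epoxy alcohol 8 (not isolated)
Conditions: mCPBA, NaHCO3, CH2Cl2, 0 °C; then camphorsulfonic acid (10 mol %), 0 °C to rt
Reagents that add atoms: mCPBA, O=C(OO)c1cccc(Cl)c1
Why: Peracid epoxidation picks the electron-rich trisubstituted alkene over the hindered 1,1-disubstituted one, and acid-catalysed opening of the epoxide by the equatorial C29 hydroxyl at tertiary C25 (6-endo-tet, favoured by the cation-stabilising gem-dimethyl terminus and by the strain of the alternative trans-fused oxolane) should close the pyran ring with the trans C19/C29 fusion fixed in step 5.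

Step 7
Reactants: 9 trans-fused pyranol
Product: 10 (4aR,8aR)-2,2,4a-trimethyl-5-methylidenehexahydro-2H-chromen-3(4H)-one
Conditions: Dess–Martin periodinane, NaHCO3, CH2Cl2, rt
Reagents that add atoms: none
Why: Dess–Martin oxidation merges both C23 epimers into the single pyranone, whose ketone sits between the C21 methylene and the fully substituted C25.

Step 8
Reactants: 10 trans-fused pyranone; 11 trimethylsilyldiazomethane
Product: 14 (5aR,9aR)-2,2,5a-trimethyl-6-methylideneoctahydro-1-benzoxepin-3(2H)-one, via diazonium betaine 12 (not isolated), via α-silyl oxepanone 13 (not isolated)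
Conditions: TMSCHN2 (1.5 equiv), BF3·OEt2 (1.2 equiv), CH2Cl2, −78 °C; then PPTS, MeOH, rt
Reagents that add atoms: trimethylsilyldiazomethane (11), C[Si](C)(C)C=[N+]=[N-]
Why: BF3 activates the C23 carbonyl, the diazo carbon of 11 adds to it to give betaine 12, and a 1,2-shift of the C21–C23 bond to the diazonium carbon with loss of N2 creates the C21–C22 and C22–C23 bonds; this is the Lewis-acid-promoted one-carbon homologation of cyclic ketones with trimethylsilyldiazomethane, a Tiffeneau–Demjanov-type rearrangement. The oxepane (O28, C29, C19, C21, C22, C23, C25) arises by enlargement of the existing pyran ring through this endocyclic shift and not by cyclisation, so no ring-closure geometry has to be met and the trans C19/C29 fusion is inherited. No permanent stereocentre is created, because the silyl-bearing C22 of 13 becomes a methylene on desilylation. The step needs C21 to migrate instead of C25, and the substrate secures this in two ways: C25 is quaternary and carries the ring oxygen O28, whose inductive pull makes it a poor migrating group, and the bulky Me3Si group of the betaine turns away from C25, which aligns the C23–C21 bond antiperiplanar to the leaving N2. A second insertion is held back by the hindered α-silyl ketone 13, the low temperature and the small excess of 11, and the exocyclic alkene is inert to the diazo compound without a transition metal. Mild acidic methanolysis then takes the silyl group off C22 to give 14.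

Step 9
Reactants: 14 oxepan-3-one
Product: 15 (3S,5aR,9aR)-2,2,5a-trimethyl-6-methylidenedecahydro-1-benzoxepin-3-ol
Conditions: (R)-2-methyl-CBS-oxazaborolidine (20 mol %), catecholborane, toluene, −78 °C
Reagents that add atoms: none
Why: Corey–Bakshi–Shibata reduction with oxygen-bearing quaternary C25 as the large flank and C22H2 as the small one should give the 23S carbinol whatever the conformation of the flexible oxepane.

Step 10
Reactants: 15 oxepanol
Product: 16 (3S,5aR,9aR)-3-[(tert-butyldimethylsilyl)oxy]-2,2,5a-trimethyl-6-methylidenedecahydro-1-benzoxepine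
Conditions: TBSOTf, 2,6-lutidine, CH2Cl2, 0 °C
Reagents that add atoms: tert-butyldimethylsilyl triflate, CC(C)(C)[Si](C)(C)OS(=O)(=O)C(F)(F)F
Why: Silylation of the hindered alcohol with the silyl triflate protects O24 through the oxidations and organometallic steps that follow.

Step 11
Reactants: 16 silyl ether
Product: 17 (3S,5aR,9aR)-3-[(tert-butyldimethylsilyl)oxy]-2,2,5a-trimethyl-6-methylidenedecahydro-1-benzoxepin-7-ol (C32 epimers)
Conditions: SeO2 (0.5 equiv), t-BuOOH, CH2Cl2, rt
Reagents that add atoms: tert-butyl hydroperoxide, CC(C)(C)OO (oxygen relayed by SeO2, O=[Se]=O)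
Why: Selenium dioxide allylic oxidation (ene reaction, then [2,3]-shift) can only occur at C32 because the other allylic carbon C19 is quaternary, and it returns the double bond to the exocyclic position.

Step 12
Reactants: 17 allylic alcohol
Product: 18 (3S,5aR,9aR)-3-[(tert-butyldimethylsilyl)oxy]-2,2,5a-trimethyl-6-methylideneoctahydro-1-benzoxepin-7-one
Conditions: Dess–Martin periodinane, NaHCO3, CH2Cl2, rt
Reagents that add atoms: none
Why: Oxidation of both C32 epimers gives the 2-methylidene ketone, which the neighbouring quaternary C19 shields from dimerisation; it is used at once.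

Step 13
Reactants: 18 methylidene ketone
Product: 19 (3S,5aR,7S,9aR)-3-[(tert-butyldimethylsilyl)oxy]-2,2,5a,7-tetramethyl-6-methylidenedecahydro-1-benzoxepin-7-ol
Conditions: MeLi, CeCl3, THF, −78 °C
Reagents that add atoms: methyllithium, [Li]C
Why: The organocerium reagent adds 1,2 to the enone, and the axial C20 methyl, which is 1,3-diaxial to an axial approach at C32, forces equatorial attack; this should give the 32S tertiary alcohol with axial OH syn to C20 and equatorial methyl C33.

**Left half**

Step 14
Reactants: 20 cyclopentane-1,3-dione; 21 allyl bromide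
Product: 22 2-(prop-2-en-1-yl)cyclopentane-1,3-dione
Conditions: NaOH (1 M aq), rt
Reagents that add atoms: allyl bromide (21), C=CCBr
Why: C-allylation of the dione enolate in water attaches C4 and C3 (plus a sacrificial terminal CH2) to the future ring-fusion carbon C5.

Step 15
Reactants: 22 2-allyl dione
Product: 23 3-(2-methylpropoxy)-2-(prop-2-en-1-yl)cyclopent-2-en-1-one
Conditions: i-BuOH, TsOH (cat.), toluene, reflux (Dean–Stark)
Reagents that add atoms: 2-methylpropan-1-ol, CC(C)CO
Why: Acid-catalysed enol etherification of the symmetric dione gives the vinylogous ester needed for a Stork–Danheiser carbonyl transposition.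

Step 16
Reactants: 23 vinylogous ester; 24 isobutyronitrile
Product: 26 2-methyl-2-[3-oxo-2-(prop-2-en-1-yl)cyclopent-1-en-1-yl]propanenitrile, via tertiary carbinol 25 (not isolated)
Conditions: LiN(iPr)2, 24, THF, −78 °C; then 23, −78 to 0 °C; then HCl (1 M aq), rt
Reagents that add atoms: isobutyronitrile (24), CC(C)C#N; water, O
Why: Stork–Danheiser sequence: the small, strongly nucleophilic lithiated nitrile adds 1,2 to the vinylogous ester carbonyl, and acid hydrolysis of the enol ether with loss of water transposes the enone, which joins C6 to quaternary C12 and leaves C9 as the ketone.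

Step 17
Reactants: 26 enone nitrile
Product: 27 2-[(3R)-3-hydroxy-3-methyl-2-(prop-2-en-1-yl)cyclopent-1-en-1-yl]-2-methylpropanenitrile
Conditions: Me2Zn (3 equiv), Ti(OiPr)4 (1.2 equiv), trans-cyclohexane-1,2-diamine bis(hydroxycamphorsulfonamide) ligand (10 mol %), toluene/hexane, rt; aq NH4Cl
Reagents that add atoms: dimethylzinc, C[Zn]C
Why: Titanium-promoted catalytic asymmetric 1,2-addition of dimethylzinc to a cyclic α-substituted enone, a substrate class in which the α-substituent (here allyl) differentiates the carbonyl flanks, should give the 9R tertiary allylic alcohol; the nitrile is inert.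

Step 18
Reactants: 27 hydroxy nitrile
Product: 29 2-[(3R)-3-hydroxy-3-methyl-2-(prop-2-en-1-yl)cyclopent-1-en-1-yl]-2-methylpropanal, via aldimine 28 (not isolated)
Conditions: i-Bu2AlH (3 equiv), toluene, −78 °C; then aq potassium sodium tartrate; then wet SiO2
Reagents that add atoms: water, O
Why: Partial reduction of the hindered tertiary nitrile stops at the N-aluminated aldimine, which hydrolyses on work-up to the non-enolisable aldehyde C15; one equivalent of hydride is used up by the tertiary hydroxyl.

Step 19
Reactants: 29 hydroxy aldehyde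
Product: 30 (1R)-3-(3-hydroxy-2-methylpent-4-en-2-yl)-1-methyl-2-(prop-2-en-1-yl)cyclopent-2-en-1-ol (C15 epimers)
Conditions: CH2=CHMgBr (2.5 equiv), THF, 0 °C; aq NH4Cl
Reagents that add atoms: vinylmagnesium bromide, C=C[Mg]Br
Why: Grignard addition to the neopentyl aldehyde brings in C2 as a vinyl carbinol; the C15 configuration does not matter because C15 becomes a ketone in step 21.

Step 20
Reactants: 30 diene diol
Product: 31 (1R)-1,4,4-trimethyl-1,2,3,4,5,8-hexahydroazulene-1,5-diol (C15 epimers)
Conditions: second-generation Grubbs catalyst RuCl2(=CHPh)(H2IMes)(PCy3) (5 mol %), CH2Cl2, 40 °C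
Reagents that add atoms: none
Why: Ring-closing metathesis of the two monosubstituted alkenes, held cis on the C5=C6 double bond, closes the seven-membered ring at C2=C3; the tetrasubstituted alkene takes no part.

Step 21
Reactants: 31 bicyclic diol
Product: 32 (1R)-1-hydroxy-1,4,4-trimethyl-2,3,4,8-tetrahydroazulen-5(1H)-one
Conditions: MnO2, CH2Cl2, rt
Reagents that add atoms: none
Why: Manganese dioxide oxidises only the secondary allylic alcohol at C15, so a single dienone results and no second hydroxyl remains to misdirect the hydrogenation.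

Step 22
Reactants: 32 dienone
Product: 33 (1R)-1-hydroxy-1,4,4-trimethyloctahydroazulen-5(1H)-one, cis-fused, H5 and H6 cis to the hydroxyl
Conditions: [Ir(cod)(PCy3)(py)]PF6 (10 mol %), H2 (1 to 50 bar), CH2Cl2, rt
Reagents that add atoms: none
Why: Hydroxyl-directed hydrogenation with the cationic iridium catalyst, one of the few that reduce tetrasubstituted alkenes, should deliver hydrogen to C5 and C6 from the face of the C9 hydroxyl and so set the cis fusion with H5 and H6 syn to O11, while the C2=C3 enone bond is reduced as well; pressure may be needed because C9 and C12 flank the alkene.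

Step 23
Reactants: 33 hydroxy ketone
Product: 34 (1R)-1,4,4-trimethyl-1-[(triethylsilyl)oxy]octahydroazulen-5(1H)-one, cis-fused
Conditions: TESOTf, 2,6-lutidine, CH2Cl2, −78 °C
Reagents that add atoms: triethylsilyl triflate, CC[Si](CC)(CC)OS(=O)(=O)C(F)(F)F
Why: Low-temperature silylation with the silyl triflate and a hindered pyridine caps the tertiary alcohol without enolising the ketone, so the strong bases and the triflating agent of the next steps meet no free hydroxyl.

Step 24
Reactants: 34 silyloxy ketone
Product: 35 (1R)-1,4,4-trimethyl-1-[(triethylsilyl)oxy]-1,2,3,3a,4,7,8,8a-octahydroazulen-5-yl trifluoromethanesulfonate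
Conditions: KN(SiMe3)2, PhNTf2, THF, −78 °C
Reagents that add atoms: N-phenylbis(trifluoromethanesulfonimide), O=S(=O)(N(c1ccccc1)S(=O)(=O)C(F)(F)F)C(F)(F)F
Why: The ketone can enolise only towards C2 because C12 is quaternary, so enolate O-triflation gives a single vinyl triflate.

Step 25
Reactants: 35 vinyl triflate
Product: 36 (1R)-1,4,4-trimethyl-1-[(triethylsilyl)oxy]-1,2,3,3a,4,7,8,8a-octahydroazulene-5-carbaldehyde
Conditions: Pd(OAc)2 (5 mol %), dppp, CO (1 atm), Et3SiH, Et3N, DMF, 70 °C
Reagents that add atoms: carbon monoxide, [C-]#[O+]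
Why: Palladium-catalysed reductive carbonylation (formylation) of the vinyl triflate by oxidative addition, CO insertion and hydride transfer from the silane introduces C16 as the aldehyde of a C2=C15 enal.

Step 26
Reactants: 36 enal
Product: 39 (E)-{(1R)-1,4,4,6-tetramethyl-1-[(triethylsilyl)oxy]octahydroazulen-5(1H)-ylidene}methyl trifluoromethanesulfonate, via silyl enol ether 37 (not isolated), via lithium enolate 38 (not isolated)
Conditions: Me2CuLi (from MeLi and CuI), TMSCl, THF, −78 °C; then MeLi, 0 °C; then PhNTf2, −78 °C to rt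
Reagents that add atoms: lithium dimethylcuprate, [Li+].C[Cu-]C; N-phenylbis(trifluoromethanesulfonimide), O=S(=O)(N(c1ccccc1)S(=O)(=O)C(F)(F)F)C(F)(F)F
Why: Silyl-chloride-accelerated conjugate addition of the cuprate should deliver methyl C1 to C2 from the exo face of the cis-fused bicycle (the face of H5 and H6), and because the formyl oxygen avoids the gem-dimethyl carbon C12 the enal should react s-cis and give the enolate with oxygen syn to C2; that geometry is kept through silyl cleavage by MeLi and O-triflation to the (E)-enol triflate.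

**Union and end game**

Step 27
Reactants: 19 exocyclic alkene; 39 enol triflate
Product: 41 coupled bis-silyl ether, via alkylborane 40 (not isolated)
Conditions: 19, 9-BBN (2.5 equiv), THF, rt to 50 °C; then 39, Pd(dppf)Cl2 (10 mol %), AsPh3, Cs2CO3, DMF/H2O, rt to 50 °C
Reagents that add atoms: none
Why: 9-BBN should add to the exocyclic alkene with boron at C17 and hydrogen at C18 from the axial face opposite the two flanking axial groups (C20 methyl and O34), which sets 18R with C17 equatorial, and B-alkyl Suzuki–Miyaura coupling with the enol triflate then forms C16–C17 with retention of alkene geometry.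

Step 28
Reactants: 41 coupled bis-silyl ether
Product: 42 CNP0167890.3 (target)
Conditions: Bu4NF, THF, 50 °C
Reagents that add atoms: none
Why: Fluoride cleaves both silyl ethers (at O24 and O11) under basic conditions that spare the tertiary alcohols and the trisubstituted alkene.

**Compound list**

1 | 2-methylcyclohexane-1,3-dione | CC1C(=O)CCCC1=O | starting material
2 | prenyl bromide (1-bromo-3-methylbut-2-ene) | CC(C)=CCBr | starting material
3 | 2-methyl-2-(3-methylbut-2-en-1-yl)cyclohexane-1,3-dione | CC(C)=CCC1(C)C(=O)CCCC1=O | intermediate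
4 | (2S,3S)-3-hydroxy-2-methyl-2-(3-methylbut-2-en-1-yl)cyclohexan-1-one | O=C1CCC[C@H](O)[C@]1(C)CC=C(C)C | intermediate
5 | (1S,2R)-2-methyl-3-methylidene-2-(3-methylbut-2-en-1-yl)cyclohexan-1-ol (OH cis to prenyl) | C=C1CCC[C@H](O)[C@]1(C)CC=C(C)C | intermediate
6 | (R)-2-methyl-3-methylidene-2-(3-methylbut-2-en-1-yl)cyclohexan-1-one | C=C1CCCC(=O)[C@]1(C)CC=C(C)C | intermediate
7 | (1R,2R)-2-methyl-3-methylidene-2-(3-methylbut-2-en-1-yl)cyclohexan-1-ol (OH trans to prenyl) | C=C1CCC[C@@H](O)[C@]1(C)CC=C(C)C | intermediate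
8 | (1R,2R)-2-[(3,3-dimethyloxiran-2-yl)methyl]-2-methyl-3-methylidenecyclohexan-1-ol (epoxide epimers) | C=C1CCC[C@@H](O)[C@]1(C)CC1OC1(C)C | intermediate
9 | (4aR,8aR)-2,2,4a-trimethyl-5-methylideneoctahydro-2H-chromen-3-ol (trans-fused, C23 epimers) | C=C1[C@@]2(C)CC(O)C(C)(C)O[C@@H]2CCC1 | intermediate
10 | (4aR,8aR)-2,2,4a-trimethyl-5-methylidenehexahydro-2H-chromen-3(4H)-one | C=C1[C@@]2(C)CC(=O)C(C)(C)O[C@@H]2CCC1 | intermediate
11 | trimethylsilyldiazomethane | C[Si](C)(C)C=[N+]=[N-] | starting material
12 | BF3-bound diazonium betaine from addition of 11 to C23 of 10 | C=C1[C@@]2(C)CC(O[B-](F)(F)F)(C([N+]#N)[Si](C)(C)C)C(C)(C)O[C@@H]2CCC1 | intermediate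
13 | (5aR,9aR)-2,2,5a-trimethyl-6-methylidene-4-(trimethylsilyl)octahydro-1-benzoxepin-3(2H)-one (C22 epimers) | C=C1[C@@]2(C)CC([Si](C)(C)C)C(=O)C(C)(C)O[C@@H]2CCC1 | intermediate
14 | (5aR,9aR)-2,2,5a-trimethyl-6-methylideneoctahydro-1-benzoxepin-3(2H)-one | C=C1[C@@]2(C)CCC(=O)C(C)(C)O[C@@H]2CCC1 | intermediate
15 | (3S,5aR,9aR)-2,2,5a-trimethyl-6-methylidenedecahydro-1-benzoxepin-3-ol | C=C1[C@@]2(C)CC[C@H](O)C(C)(C)O[C@@H]2CCC1 | intermediate
16 | (3S,5aR,9aR)-3-[(tert-butyldimethylsilyl)oxy]-2,2,5a-trimethyl-6-methylidenedecahydro-1-benzoxepine | C=C1[C@@]2(C)CC[C@H](O[Si](C)(C)C(C)(C)C)C(C)(C)O[C@@H]2CCC1 | intermediate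
17 | (3S,5aR,9aR)-3-[(tert-butyldimethylsilyl)oxy]-2,2,5a-trimethyl-6-methylidenedecahydro-1-benzoxepin-7-ol (C32 epimers) | C=C1[C@@]2(C)CC[C@H](O[Si](C)(C)C(C)(C)C)C(C)(C)O[C@@H]2CCC1O | intermediate
18 | (3S,5aR,9aR)-3-[(tert-butyldimethylsilyl)oxy]-2,2,5a-trimethyl-6-methylideneoctahydro-1-benzoxepin-7-one | C=C1[C@@]2(C)CC[C@H](O[Si](C)(C)C(C)(C)C)C(C)(C)O[C@@H]2CCC1=O | intermediate
19 | (3S,5aR,7S,9aR)-3-[(tert-butyldimethylsilyl)oxy]-2,2,5a,7-tetramethyl-6-methylidenedecahydro-1-benzoxepin-7-ol | C=C1[C@@]2(C)CC[C@H](O[Si](C)(C)C(C)(C)C)C(C)(C)O[C@@H]2CC[C@]1(C)O | intermediate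
20 | cyclopentane-1,3-dione | O=C1CCC(=O)C1 | starting material
21 | allyl bromide (3-bromoprop-1-ene) | C=CCBr | starting material
22 | 2-(prop-2-en-1-yl)cyclopentane-1,3-dione | C=CCC1C(=O)CCC1=O | intermediate
23 | 3-(2-methylpropoxy)-2-(prop-2-en-1-yl)cyclopent-2-en-1-one | C=CCC1=C(OCC(C)C)CCC1=O | intermediate
24 | isobutyronitrile (2-methylpropanenitrile) | CC(C)C#N | starting material
25 | 2-[1-hydroxy-3-(2-methylpropoxy)-2-(prop-2-en-1-yl)cyclopent-2-en-1-yl]-2-methylpropanenitrile (formed as its lithium alkoxide) | C=CCC1=C(OCC(C)C)CCC1(O)C(C)(C)C#N | intermediate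
26 | 2-methyl-2-[3-oxo-2-(prop-2-en-1-yl)cyclopent-1-en-1-yl]propanenitrile | C=CCC1=C(C(C)(C)C#N)CCC1=O | intermediate
27 | 2-[(3R)-3-hydroxy-3-methyl-2-(prop-2-en-1-yl)cyclopent-1-en-1-yl]-2-methylpropanenitrile | C=CCC1=C(C(C)(C)C#N)CC[C@@]1(C)O | intermediate
28 | aldimine of 29 (formed as its N-aluminium derivative) | C=CCC1=C(C(C)(C)C=N)CC[C@@]1(C)O | intermediate
29 | 2-[(3R)-3-hydroxy-3-methyl-2-(prop-2-en-1-yl)cyclopent-1-en-1-yl]-2-methylpropanal | C=CCC1=C(C(C)(C)C=O)CC[C@@]1(C)O | intermediate
30 | (1R)-3-(3-hydroxy-2-methylpent-4-en-2-yl)-1-methyl-2-(prop-2-en-1-yl)cyclopent-2-en-1-ol (C15 epimers) | C=CCC1=C(C(C)(C)C(O)C=C)CC[C@@]1(C)O | intermediate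
31 | (1R)-1,4,4-trimethyl-1,2,3,4,5,8-hexahydroazulene-1,5-diol (C15 epimers) | OC1C=CCC2=C(CC[C@@]2(C)O)C1(C)C | intermediate
32 | (1R)-1-hydroxy-1,4,4-trimethyl-2,3,4,8-tetrahydroazulen-5(1H)-one | O=C1C=CCC2=C(CC[C@@]2(C)O)C1(C)C | intermediate
33 | (1R)-1-hydroxy-1,4,4-trimethyloctahydroazulen-5(1H)-one, cis-fused, H5 and H6 cis to OH | O=C1CCC[C@@H]2[C@@H](CC[C@@]2(C)O)C1(C)C | intermediate
34 | triethylsilyl ether of 33 | O=C1CCC[C@@H]2[C@@H](CC[C@@]2(C)O[Si](CC)(CC)CC)C1(C)C | intermediate
35 | (1R)-1,4,4-trimethyl-1-[(triethylsilyl)oxy]-1,2,3,3a,4,7,8,8a-octahydroazulen-5-yl trifluoromethanesulfonate, cis-fused | O=S(=O)(OC1=CCC[C@@H]2[C@@H](CC[C@@]2(C)O[Si](CC)(CC)CC)C1(C)C)C(F)(F)F | intermediate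
36 | (1R)-1,4,4-trimethyl-1-[(triethylsilyl)oxy]-1,2,3,3a,4,7,8,8a-octahydroazulene-5-carbaldehyde, cis-fused | O=CC1=CCC[C@@H]2[C@@H](CC[C@@]2(C)O[Si](CC)(CC)CC)C1(C)C | intermediate
37 | (E)-trimethylsilyl enol ether of the C16 aldehyde, C2 methyl cis to H5 and H6 | C[C@@H]1CC[C@@H]2[C@@H](CC[C@@]2(C)O[Si](CC)(CC)CC)C(C)(C)/C1=C/O[Si](C)(C)C | intermediate
38 | lithium (E)-enolate of the C16 aldehyde | C[C@@H]1CC[C@@H]2[C@@H](CC[C@@]2(C)O[Si](CC)(CC)CC)C(C)(C)/C1=C/[O-].[Li+] | intermediate
39 | (E)-{(1R)-1,4,4,6-tetramethyl-1-[(triethylsilyl)oxy]octahydroazulen-5(1H)-ylidene}methyl trifluoromethanesulfonate, cis-fused, C2 methyl cis to H5 and H6 | C[C@@H]1CC[C@@H]2[C@@H](CC[C@@]2(C)O[Si](CC)(CC)CC)C(C)(C)/C1=C/OS(=O)(=O)C(F)(F)F | intermediate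
40 | B-alkyl-9-BBN adduct of 19 (boron on C17, 18R) | C(B1C2CCCC1CCC2)[C@@H]1[C@@]2(C)CC[C@H](O[Si](C)(C)C(C)(C)C)C(C)(C)O[C@@H]2CC[C@]1(C)O | intermediate
41 | target with O24 as tert-butyldimethylsilyl ether and O11 as triethylsilyl ether | C[C@@H]1CC[C@@H]2[C@@H](CC[C@@]2(C)O[Si](CC)(CC)CC)C(C)(C)/C1=C/C[C@@H]1[C@@]2(C)CC[C@H](O[Si](C)(C)C(C)(C)C)C(C)(C)O[C@@H]2CC[C@]1(C)O | intermediate
42 | CNP0167890.3 | C[C@@H]1CC[C@@H]2[C@@H](CC[C@@]2(C)O)C(C)(C)/C1=C/C[C@@H]1[C@@]2(C)CC[C@H](O)C(C)(C)O[C@@H]2CC[C@]1(C)O | target

**Step count**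

Total: 28 steps (13 to alkene 19, 13 to enol triflate 39, 2 after union).
Longest linear sequence: 15 steps (steps 1–13, 27, 28; the branch of steps 14–26, 27, 28 is equally long).

**Steps most likely to fail, with fallbacks**

1. Step 8. What may go wrong: migration of C25 instead of C21, or repeated insertion. Fallback, from pyranone 10 back to oxepanone 14: the carbon is inserted in stages with the regiochemistry fixed by enolisation, which is possible only towards C21. LiN(iPr)2 and TMSCl give the silyl enol ether F1. Et2Zn and CH2I2 cyclopropanate its electron-rich double bond to the siloxycyclopropane F2. FeCl3 in DMF cleaves the internal cyclopropane bond (Saegusa–Ito ring expansion) to the β-chloro oxepanone F3. NaOAc in MeOH eliminates HCl to the oxepenone F4, and conjugate reduction with [CuH(PPh3)]6 gives 14.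

2. Step 6. What may go wrong: competing 5-exo attack of the hydroxyl at C23, which would give the oxolane. Fallback, from alcohol 7 back to pyranol 9: ring closure is moved to the alkene stage, where Markovnikov addition dictates the mode. Hg(OCOCF3)2 in MeCN followed by aqueous NaCl gives, by intramolecular alkoxymercuration, the organomercurial F5 with oxygen on tertiary C25 and mercury on C23. NaBH4 under O2 in DMF then replaces mercury by hydroxyl to give 9.

3. Step 26. What may go wrong: 1,2-addition to the aldehyde, poor facial selectivity at C2, or loss of enolate geometry. Fallback, from ketone 34 back to enol triflate 39 (steps 24 and 25 are then not used): LiN(iPr)2 and MeI methylate the only enolisable position from the exo face to give the 2-methyl ketone F6. Takai–Lombardo methylenation (Zn, CH2Br2, TiCl4) gives the exocyclic alkene F7. 9-BBN followed by H2O2/NaOH gives the primary alcohol F8, and Dess–Martin oxidation gives the aldehyde F9. Deprotonation with KN(SiMe3)2, in which the enolate oxygen turns away from the quaternary C12, and trapping with PhNTf2 give 39.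

**Further compounds**

F1 | step 8 | trimethylsilyl enol ether of 10 (C21=C23) | C=C1[C@@]2(C)C=C(O[Si](C)(C)C)C(C)(C)O[C@@H]2CCC1
F2 | step 8 | siloxycyclopropane (C22 bridging C21 and C23) | C=C1[C@@]2(C)C3CC3(O[Si](C)(C)C)C(C)(C)O[C@@H]2CCC1
F3 | step 8 | β-chloro oxepanone (Cl on C21) | C=C1[C@@]2(C)C(Cl)CC(=O)C(C)(C)O[C@@H]2CCC1
F4 | step 8 | oxepenone (C21=C22) | C=C1[C@@]2(C)C=CC(=O)C(C)(C)O[C@@H]2CCC1
F5 | step 6 | chloromercurio pyran (HgCl on C23) | C=C1[C@@]2(C)CC([Hg]Cl)C(C)(C)O[C@@H]2CCC1
F6 | step 26 | 2-methyl ketone (C1 on C2, cis to H5 and H6) | C[C@@H]1CC[C@@H]2[C@@H](CC[C@@]2(C)O[Si](CC)(CC)CC)C(C)(C)C1=O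
F7 | step 26 | exocyclic alkene C15=C16 | C[C@@H]1CC[C@@H]2[C@@H](CC[C@@]2(C)O[Si](CC)(CC)CC)C(C)(C)C1=C
F8 | step 26 | primary alcohol at C16 (C15 epimers) | C[C@@H]1CC[C@@H]2[C@@H](CC[C@@]2(C)O[Si](CC)(CC)CC)C(C)(C)C1CO
F9 | step 26 | aldehyde at C16 (C15 epimers) | C[C@@H]1CC[C@@H]2[C@@H](CC[C@@]2(C)O[Si](CC)(CC)CC)C(C)(C)C1C=O
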